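**Strategy.** The plan cuts the C2–C3 bond of the dihydrofuran ring that carries the cis-styryl arm. C2 is a benzylic O–CH carbon and C3 a diarylmethine between C3a of the resorcinol ring and C4′ of the second benzofuran: the footprint of a diaryl carbene inserted into an aryl 4-methoxybenzyl ether. The key step oxidises a hydrazone to the diazo compound and closes this ring by Rh(II)-catalysed 1,5-C–H insertion, setting C2 and C3 in one catalyst-controlled event on a precursor that already holds the other dihydrofuran, itself made the same way from the same aldehyde with the mirror-image catalyst. Acid then turns the cis ring trans, and the Z-alkene arrives last by Suzuki coupling.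

Key step: step 12

Assumption: Rh2(R-PTAD)4 is taken to give the (3R)- and Rh2(S-PTAD)4 the (3S)-configured insertion product, the first-formed ring being 2,3-cis in each case; if the sense of induction is the reverse, the two catalysts change places.

**Route**

Step 1
Reactants: 1 1-bromo-3,5-dimethoxybenzene
Product: 2 2-bromo-4,6-dimethoxybenzaldehyde
Conditions: POCl3, DMF, 0 → 90 °C; then H2O
Reagents that add atoms: N,N-dimethylformamide CN(C)C=O; water O
Why: Vilsmeier–Haack formylation should go at the position para to one methoxy group and next to bromine, not between the two methoxy groups, as is usual for 5-substituted 1,3-dimethoxybenzenes.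

Step 2
Reactants: 2 2-bromo-4,6-dimethoxybenzaldehyde
Product: 3 2-bromo-6-hydroxy-4-methoxybenzaldehyde
Conditions: BCl3, CH2Cl2, −78 → 0 °C; then H2O
Reagents that add atoms: none
Why: Chelation of BCl3 between the aldehyde oxygen and the ortho methoxy group should direct the Lewis-acid ether cleavage to that methyl ether only.

Step 3
Reactants: 3 2-bromo-6-hydroxy-4-methoxybenzaldehyde; 4 4-methoxybenzyl chloride
Product: 5 2-bromo-4-methoxy-6-[(4-methoxybenzyl)oxy]benzaldehyde
Conditions: K2CO3, KI (cat.), DMF, 60 °C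
Reagents that add atoms: none
Why: Williamson etherification of the phenoxide with a reactive benzylic chloride; this aldehyde serves both benzofuran units.

Step 4
Reactants: 5 2-bromo-4-methoxy-6-[(4-methoxybenzyl)oxy]benzaldehyde; 6 3,5-dimethoxyphenylmagnesium chloride
Product: 7 rac-{2-bromo-4-methoxy-6-[(4-methoxybenzyl)oxy]phenyl}(3,5-dimethoxyphenyl)methanol
Conditions: THF, 0 °C; then H2O
Reagents that add atoms: none
Why: Grignard addition to the aldehyde is faster than any reaction at the aryl bromide, and the racemic carbinol centre is erased in step 5.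

Step 5
Reactants: 7 rac-diarylmethanol
Product: 8 {2-bromo-4-methoxy-6-[(4-methoxybenzyl)oxy]phenyl}(3,5-dimethoxyphenyl)methanone
Conditions: Dess–Martin periodinane, CH2Cl2, rt
Reagents that add atoms: none
Why: Dess–Martin oxidation of a doubly benzylic secondary alcohol is fast and leaves the benzyl ether and the aryl bromide untouched.

Step 6
Reactants: 8 diaryl ketone
Product: 9 hydrazone of ketone 8 (E/Z mixture)
Conditions: N2H4·H2O, AcOH (cat.), EtOH, 90 °C (sealed tube)
Reagents that add atoms: hydrazine NN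
Why: Acid-catalysed condensation with excess hydrazine should give the hydrazone, heat being needed for the di-ortho-substituted carbonyl group.

Step 7
Reactants: 9 hydrazone of ketone 8
Product: 11 (2S,3R)-4-bromo-3-(3,5-dimethoxyphenyl)-6-methoxy-2-(4-methoxyphenyl)-2,3-dihydro-1-benzofuran (2,3-cis), via diaryldiazomethane 10 (not isolated)
Conditions: MnO2, CH2Cl2, rt, filter; then Rh2(R-PTAD)4 (1 mol%), CH3CN, 0 °C → rt
Reagents that add atoms: none
Why: Dehydrogenation to the diazo compound and Rh(II)-catalysed intramolecular 1,5-C–H insertion of the donor/donor carbene into the benzylic ether C–H should close the ring, with C3 set by the chiral carboxylate catalyst and C2 cis to it by the insertion geometry.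

Step 8
Reactants: 11 cis-dihydrobenzofuran (2S,3R)
Product: 12 (2R,3R)-4-bromo-3-(3,5-dimethoxyphenyl)-6-methoxy-2-(4-methoxyphenyl)-2,3-dihydro-1-benzofuran (2,3-trans)
Conditions: TFA, CH2Cl2, 0 °C → rt
Reagents that add atoms: none
Why: Acid-mediated epimerisation: reversible ionisation of the benzylic C2–O bond to a 4-methoxybenzyl cation held next to its phenol should re-close to the more stable 2,3-trans ring, inverting C2 only.

Step 9
Reactants: 12 trans-bromide (2R,3R); 5 2-bromo-4-methoxy-6-[(4-methoxybenzyl)oxy]benzaldehyde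
Product: 13 {2-bromo-4-methoxy-6-[(4-methoxybenzyl)oxy]phenyl}[(2R,3R)-3-(3,5-dimethoxyphenyl)-6-methoxy-2-(4-methoxyphenyl)-2,3-dihydro-1-benzofuran-4-yl]methanol (both carbinol epimers)
Conditions: n-BuLi, THF, −78 °C; then 5, −78 → −20 °C; then H2O
Reagents that add atoms: none
Why: Bromine–lithium exchange at C4′ followed by 1,2-addition of the aryllithium to the aldehyde outruns exchange with the bromide of 5, and the new carbinol centre is erased in step 10.

Step 10
Reactants: 13 diarylmethanol (epimer mixture)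
Product: 14 {2-bromo-4-methoxy-6-[(4-methoxybenzyl)oxy]phenyl}[(2R,3R)-3-(3,5-dimethoxyphenyl)-6-methoxy-2-(4-methoxyphenyl)-2,3-dihydro-1-benzofuran-4-yl]methanone
Conditions: Dess–Martin periodinane, CH2Cl2, rt
Reagents that add atoms: none
Why: Dess–Martin oxidation should convert both epimers into one ketone without touching the benzylic ethers.

Step 11
Reactants: 14 diaryl ketone
Product: 15 hydrazone of ketone 14 (E/Z mixture)
Conditions: N2H4·H2O (excess), AcOH (cat.), n-BuOH, 120 °C (sealed tube)
Reagents that add atoms: hydrazine NN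
Why: Hydrazone condensation as in step 6, under more forcing conditions because the carbonyl group has three ortho substituents.

Step 12
Reactants: 15 hydrazone of ketone 14
Product: 17 (2R,3S)-4-bromo-3-[(2R,3R)-3-(3,5-dimethoxyphenyl)-6-methoxy-2-(4-methoxyphenyl)-2,3-dihydro-1-benzofuran-4-yl]-6-methoxy-2-(4-methoxyphenyl)-2,3-dihydro-1-benzofuran (new ring 2,3-cis), via diaryldiazomethane 16 (not isolated)
Conditions: MnO2, CH2Cl2, 0 °C → rt, filter; then Rh2(S-PTAD)4 (2 mol%), CH2Cl2/CH3CN, 0 °C → rt
Reagents that add atoms: none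
Why: MnO2 dehydrogenates 15 to the diaryldiazomethane 16, from which the chiral Rh(II) carboxylate forms a donor/donor carbene at the future C3; this inserts into one of the two diastereotopic C–H bonds of the ArO–CH2–Ar group through a five-membered, hydride-transfer-like transition state. The closest known reaction type is the enantioselective intramolecular C–H insertion of diaryl rhodium carbenes into aryl benzyl ethers, which gives 2,3-diaryl-2,3-dihydrobenzofurans. The one ring that closes is the dihydrofuran, by C–C bond formation between the carbene carbon and the ether carbon (1,5-insertion, ring size five). C3 is set by the facial bias of the catalyst at the carbene carbon, and C2 follows from the suprafacial delivery that places the two aryl groups cis (2R,3S); C2 is corrected in step 13. The step needs catalyst control over the bias of the resident (2R,3R) ring, and site selectivity for the ether C–H over the 3,5-dimethoxyphenyl ring and the C–H bonds of the existing dihydrofuran. The ether C–H is the only hydridic C–H that lies 1,5 to the carbene (C2′–H and C3′–H would give a bridged or four-membered ring), and the weakly electrophilic donor/donor carbene should spare the arene.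

Step 13
Reactants: 17 cis,trans-bis(dihydrobenzofuran) (2R,3S)
Product: 18 (2S,3S)-4-bromo-3-[(2R,3R)-3-(3,5-dimethoxyphenyl)-6-methoxy-2-(4-methoxyphenyl)-2,3-dihydro-1-benzofuran-4-yl]-6-methoxy-2-(4-methoxyphenyl)-2,3-dihydro-1-benzofuran (both rings 2,3-trans)
Conditions: TFA, CH2Cl2, −20 → 0 °C, short contact
Reagents that add atoms: none
Why: Acid-mediated epimerisation as in step 8 should invert C2 of the new ring to the stable trans arrangement, while C3 and the already trans ring keep their configuration.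

Step 14
Reactants: 18 hexamethyl ether (2S,3S,2′R,3′R)
Product: 19 5-[(2R,3R)-4-[(2S,3S)-4-bromo-6-hydroxy-2-(4-hydroxyphenyl)-2,3-dihydro-1-benzofuran-3-yl]-6-hydroxy-2-(4-hydroxyphenyl)-2,3-dihydro-1-benzofuran-3-yl]benzene-1,3-diol
Conditions: BBr3, CH2Cl2, −78 °C → rt; then H2O
Reagents that add atoms: none
Why: Lewis-acid cleavage of the six aryl methyl ethers is done before the acid-sensitive cis-stilbene exists, the aryl bromide is inert, and any benzylic C–O ionisation can only re-close to the trans rings.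

Step 15
Reactants: 20 tert-butyl(4-ethynylphenoxy)dimethylsilane
Product: 21 (Z)-tert-butyldimethyl{4-[2-(4,4,5,5-tetramethyl-1,3,2-dioxaborolan-2-yl)ethenyl]phenoxy}silane
Conditions: [Rh(cod)Cl]2 (1.5 mol%), P(i-Pr)3 (6 mol%), Et3N, cyclohexane, rt
Reagents that add atoms: pinacolborane CC1(C)OBOC1(C)C
Why: Rh-catalysed formal trans-hydroboration of a terminal alkyne through a vinylidene intermediate should place boron at the terminus and give the Z-alkenylboronate.

Step 16
Reactants: 19 hexaphenol bromide; 21 (Z)-alkenylboronate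
Product: 23 cis-miyabenol C, via silyl ether 22 (not isolated)
Conditions: SPhos Pd G3 (5 mol%), K3PO4, THF/H2O (degassed), 45 °C; then TBAF, AcOH, rt
Reagents that add atoms: none
Why: Suzuki–Miyaura coupling of the aryl bromide with the alkenylboronate is stereoretentive and tolerates phenoxides, so the Z geometry of 21 should be carried into the stilbene, and fluoride then removes the single aryl silyl ether under near-neutral conditions.

**Compound list**

1 | 1-bromo-3,5-dimethoxybenzene | COc1cc(Br)cc(OC)c1 | starting material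
2 | 2-bromo-4,6-dimethoxybenzaldehyde | COc1cc(Br)c(C=O)c(OC)c1 | intermediate
3 | 2-bromo-6-hydroxy-4-methoxybenzaldehyde | COc1cc(O)c(C=O)c(Br)c1 | intermediate
4 | 4-methoxybenzyl chloride | COc1ccc(CCl)cc1 | starting material
5 | 2-bromo-4-methoxy-6-[(4-methoxybenzyl)oxy]benzaldehyde | COc1ccc(COc2cc(OC)cc(Br)c2C=O)cc1 | intermediate
6 | 3,5-dimethoxyphenylmagnesium chloride (THF solution) | COc1cc(OC)cc([Mg]Cl)c1 | starting material
7 | rac-{2-bromo-4-methoxy-6-[(4-methoxybenzyl)oxy]phenyl}(3,5-dimethoxyphenyl)methanol | COc1ccc(COc2cc(OC)cc(Br)c2C(O)c2cc(OC)cc(OC)c2)cc1 | intermediate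
8 | {2-bromo-4-methoxy-6-[(4-methoxybenzyl)oxy]phenyl}(3,5-dimethoxyphenyl)methanone | COc1ccc(COc2cc(OC)cc(Br)c2C(=O)c2cc(OC)cc(OC)c2)cc1 | intermediate
9 | hydrazone of ketone 8 | COc1ccc(COc2cc(OC)cc(Br)c2C(=NN)c2cc(OC)cc(OC)c2)cc1 | intermediate
10 | 1-bromo-2-[diazo(3,5-dimethoxyphenyl)methyl]-5-methoxy-3-[(4-methoxybenzyl)oxy]benzene | COc1ccc(COc2cc(OC)cc(Br)c2C(=[N+]=[N-])c2cc(OC)cc(OC)c2)cc1 | intermediate (not isolated)
11 | (2S,3R)-4-bromo-3-(3,5-dimethoxyphenyl)-6-methoxy-2-(4-methoxyphenyl)-2,3-dihydro-1-benzofuran (cis) | Brc1cc(OC)cc2c1[C@@H](c1cc(OC)cc(OC)c1)[C@@H](c1ccc(OC)cc1)O2 | intermediate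
12 | (2R,3R)-4-bromo-3-(3,5-dimethoxyphenyl)-6-methoxy-2-(4-methoxyphenyl)-2,3-dihydro-1-benzofuran (trans) | Brc1cc(OC)cc2c1[C@@H](c1cc(OC)cc(OC)c1)[C@H](c1ccc(OC)cc1)O2 | intermediate
13 | {2-bromo-4-methoxy-6-[(4-methoxybenzyl)oxy]phenyl}[(2R,3R)-3-(3,5-dimethoxyphenyl)-6-methoxy-2-(4-methoxyphenyl)-2,3-dihydro-1-benzofuran-4-yl]methanol (carbinol epimers) | COc1ccc(COc2cc(OC)cc(Br)c2C(O)c2cc(OC)cc3c2[C@@H](c2cc(OC)cc(OC)c2)[C@H](c2ccc(OC)cc2)O3)cc1 | intermediate
14 | {2-bromo-4-methoxy-6-[(4-methoxybenzyl)oxy]phenyl}[(2R,3R)-3-(3,5-dimethoxyphenyl)-6-methoxy-2-(4-methoxyphenyl)-2,3-dihydro-1-benzofuran-4-yl]methanone | COc1ccc(COc2cc(OC)cc(Br)c2C(=O)c2cc(OC)cc3c2[C@@H](c2cc(OC)cc(OC)c2)[C@H](c2ccc(OC)cc2)O3)cc1 | intermediate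
15 | hydrazone of ketone 14 | COc1ccc(COc2cc(OC)cc(Br)c2C(=NN)c2cc(OC)cc3c2[C@@H](c2cc(OC)cc(OC)c2)[C@H](c2ccc(OC)cc2)O3)cc1 | intermediate
16 | diaryldiazomethane from 15 | COc1ccc(COc2cc(OC)cc(Br)c2C(=[N+]=[N-])c2cc(OC)cc3c2[C@@H](c2cc(OC)cc(OC)c2)[C@H](c2ccc(OC)cc2)O3)cc1 | intermediate (not isolated)
17 | (2R,3S)-4-bromo-3-[(2R,3R)-3-(3,5-dimethoxyphenyl)-6-methoxy-2-(4-methoxyphenyl)-2,3-dihydro-1-benzofuran-4-yl]-6-methoxy-2-(4-methoxyphenyl)-2,3-dihydro-1-benzofuran | Brc1cc(OC)cc2c1[C@H](c1cc(OC)cc3c1[C@@H](c1cc(OC)cc(OC)c1)[C@H](c1ccc(OC)cc1)O3)[C@H](c1ccc(OC)cc1)O2 | intermediate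
18 | (2S,3S)-4-bromo-3-[(2R,3R)-3-(3,5-dimethoxyphenyl)-6-methoxy-2-(4-methoxyphenyl)-2,3-dihydro-1-benzofuran-4-yl]-6-methoxy-2-(4-methoxyphenyl)-2,3-dihydro-1-benzofuran | Brc1cc(OC)cc2c1[C@H](c1cc(OC)cc3c1[C@@H](c1cc(OC)cc(OC)c1)[C@H](c1ccc(OC)cc1)O3)[C@@H](c1ccc(OC)cc1)O2 | intermediate
19 | 5-[(2R,3R)-4-[(2S,3S)-4-bromo-6-hydroxy-2-(4-hydroxyphenyl)-2,3-dihydro-1-benzofuran-3-yl]-6-hydroxy-2-(4-hydroxyphenyl)-2,3-dihydro-1-benzofuran-3-yl]benzene-1,3-diol | Brc1cc(O)cc2c1[C@H](c1cc(O)cc3c1[C@@H](c1cc(O)cc(O)c1)[C@H](c1ccc(O)cc1)O3)[C@@H](c1ccc(O)cc1)O2 | intermediate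
20 | tert-butyl(4-ethynylphenoxy)dimethylsilane | C#Cc1ccc(O[Si](C)(C)C(C)(C)C)cc1 | starting material
21 | (Z)-tert-butyldimethyl{4-[2-(4,4,5,5-tetramethyl-1,3,2-dioxaborolan-2-yl)ethenyl]phenoxy}silane | CC(C)(C)[Si](C)(C)Oc1ccc(/C=C\B2OC(C)(C)C(C)(C)O2)cc1 | intermediate
22 | cis-miyabenol C 4-O-(tert-butyldimethylsilyl) ether on the styryl phenol | CC(C)(C)[Si](C)(C)Oc1ccc(/C=C\c2cc(O)cc3c2[C@H](c2cc(O)cc4c2[C@@H](c2cc(O)cc(O)c2)[C@H](c2ccc(O)cc2)O4)[C@@H](c2ccc(O)cc2)O3)cc1 | intermediate (not isolated)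
23 | cis-miyabenol C, 5-[(2R,3R)-6-hydroxy-4-[(2S,3S)-6-hydroxy-2-(4-hydroxyphenyl)-4-[(Z)-2-(4-hydroxyphenyl)ethenyl]-2,3-dihydro-1-benzofuran-3-yl]-2-(4-hydroxyphenyl)-2,3-dihydro-1-benzofuran-3-yl]benzene-1,3-diol | Oc1ccc(/C=C\c2cc(O)cc3c2[C@H](c2cc(O)cc4c2[C@@H](c2cc(O)cc(O)c2)[C@H](c2ccc(O)cc2)O4)[C@@H](c2ccc(O)cc2)O3)cc1 | target

**Step count**

Total steps: 16. Longest linear sequence: 15 steps (steps 1–14 and 16, from 1 to 23); step 15 is a one-step side branch, and aldehyde 5 is used twice.

**Steps most likely to fail**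

Step 12 (key step). The carbene carbon carries three ortho substituents, so formation of the rhodium carbene and the insertion may be slow. The carbene may instead attack the nearby 3,5-dimethoxyphenyl ring, or the catalyst may not override the facial bias of the resident (2R,3R) ring. The fallback changes the ring construction to a formal [4+1] annulation; it sets out from 12 (with aldehyde 3) and comes back at 18, so steps 10–13 are bypassed. Bromide 12 is lithiated as in step 9 and added to the sodium phenoxide of 3 (NaH, THF) to give the o-hydroxybenzhydrol F1. p-Toluenesulfinic acid in CH2Cl2 converts it into the 2-[aryl(tosyl)methyl]phenol F2. The thiolanium bromide F3 is made from enantiopure trans-2,5-dimethylthiolane and 4-methoxybenzyl bromide. F2 and F3 with Cs2CO3 in CH2Cl2 should give the o-quinone methide and the sulfonium ylide; conjugate addition and SN2 closure by the phenoxide with loss of the sulfide give the trans ring of 18 directly. The chiral sulfide is relied on for the facial choice, and the enantiomer taken is the one that delivers the (2S,3S) ring.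

Step 11. Condensation at the tri-ortho-substituted carbonyl group may stall, or prolonged heating with hydrazine may degrade the material. The fallback sets out from 14 and comes back at 16. Sc(OTf)3-catalysed condensation with 1,2-bis(tert-butyldimethylsilyl)hydrazine, which is driven by silanol formation, should give the N-silyl hydrazone F4. Oxidation with (difluoroiodo)benzene and 2-chloropyridine at −78 °C → rt then gives diazo compound 16, which enters the rhodium stage of step 12.

Step 16. The Z geometry may erode during coupling, the alkenylboronate may protodeboronate, and the polyphenolate may be oxidised or bind the catalyst. The fallback sets out from 19 and comes back at 23. Copper-free Sonogashira coupling with 4-ethynylphenol (PdCl2(MeCN)2, XPhos, Cs2CO3, MeCN/H2O) gives the diarylalkyne F5. Semihydrogenation over Lindlar catalyst (H2, quinoline, MeOH/EtOAc) then delivers the cis-alkene by syn addition.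

**Further compounds**

F1 | step 12 | 3-bromo-2-{hydroxy[(2R,3R)-3-(3,5-dimethoxyphenyl)-6-methoxy-2-(4-methoxyphenyl)-2,3-dihydro-1-benzofuran-4-yl]methyl}-5-methoxyphenol | COc1cc(O)c(C(O)c2cc(OC)cc3c2[C@@H](c2cc(OC)cc(OC)c2)[C@H](c2ccc(OC)cc2)O3)c(Br)c1
F2 | step 12 | 3-bromo-2-{[(2R,3R)-3-(3,5-dimethoxyphenyl)-6-methoxy-2-(4-methoxyphenyl)-2,3-dihydro-1-benzofuran-4-yl](4-methylbenzenesulfonyl)methyl}-5-methoxyphenol | COc1cc(O)c(C(c2cc(OC)cc3c2[C@@H](c2cc(OC)cc(OC)c2)[C@H](c2ccc(OC)cc2)O3)S(=O)(=O)c2ccc(C)cc2)c(Br)c1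
F3 | step 12 | 1-(4-methoxybenzyl)-trans-2,5-dimethylthiolan-1-ium bromide (one enantiomer; the SMILES omits its configuration) | CC1CCC(C)[S+]1Cc1ccc(OC)cc1.[Br-]
F4 | step 11 | N-(tert-butyldimethylsilyl)hydrazone of ketone 14 | COc1ccc(COc2cc(OC)cc(Br)c2C(=NN[Si](C)(C)C(C)(C)C)c2cc(OC)cc3c2[C@@H](c2cc(OC)cc(OC)c2)[C@H](c2ccc(OC)cc2)O3)cc1
F5 | step 16 | 5-[(2R,3R)-6-hydroxy-4-[(2S,3S)-6-hydroxy-2-(4-hydroxyphenyl)-4-[(4-hydroxyphenyl)ethynyl]-2,3-dihydro-1-benzofuran-3-yl]-2-(4-hydroxyphenyl)-2,3-dihydro-1-benzofuran-3-yl]benzene-1,3-diol | Oc1ccc(C#Cc2cc(O)cc3c2[C@H](c2cc(O)cc4c2[C@@H](c2cc(O)cc(O)c2)[C@H](c2ccc(O)cc2)O4)[C@@H](c2ccc(O)cc2)O3)cc1
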